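Atom labels follow the indane numbering of the target: C1 and C2 are the ring CH2 groups, C3 the CH that carries the chain, C3a the ring-fusion CH, C4 the carbinol carbon, C5 and C6 CH2, C7 the CHBr carbon, C7a the quaternary fusion carbon, and C1' to C6' the chain carbons counted from the ring. Names of hydrindane intermediates use this numbering throughout.

## The problem

The target 24 is a C20 bromohydrin on a trans-fused hydrindane. The six-membered ring (C3a, C4 to C7, C7a) carries an axial tertiary alcohol at C4 and an equatorial secondary bromide at C7; the five-membered ring (C1 to C3, C3a, C7a) carries an (E)-2,6-dimethylhepta-1,5-dienyl chain at C3. Five stereocentres sit on the bicycle, C3, C3a, C7a and C7 in a row and C4 attached to C3a. The quaternary C7a is the only one that cannot be corrected after it is made, and it can steer the others: its axial methyl closes the β face at C4 and C7, and together with a substituent at C3 it fixes C3a thermodynamically (the C4 branch trans to both neighbours). The C7 bromide is neopentylic, so it cannot be introduced by substitution, and once present it is exposed to elimination and to methyl migration on ionisation. The C4 alcohol dehydrates in strong acid, and the skipped diene of the chain would not survive ozone, one-electron oxidants or radical hydrogenation, so the chain has to come last and its trisubstituted C1'=C2' alkene needs dependable E control. The enabling feature is the run C4–C5–C6–C7, bound through its two ends to the adjacent ring atoms C3a and C7a and oxidised at both ends (C4–OH; C7–Br, reachable from C7=O). This is a masked 1,4-diketone, the ozonolysis product of a 1,2-dimethylcyclobutene fused at C3a–C7a, and such a cyclobutene on a cyclopentane with a methyl at the fusion carbon is the (2+2) photoadduct 3 of enone 1 and alkyne 2.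

## Retrosynthesis

**Side chain (24 ⇒ 23 ⇒ 22 ⇒ 19 + 20 ⇒ 18).** The C5'=C6' alkene is cut first (Wittig reaction of aldehyde 23 with an isopropylidene ylide). Ester 22 is then opened at C3'–C4' by a Johnson–Claisen disconnection to allylic alcohol 19 and orthoester 20, and 19 is cut at C1'–C2' to aldehyde 18 and an isopropenyl Grignard reagent. Direct olefination of 18 with a branched ylide or sulfone would give E/Z mixtures at the trisubstituted alkene. The sigmatropic route fixes E through a chair transition state, and both carbinol epimers of 19 converge. Compound 18 has no alkene at all, so every oxidative and radical operation can be placed before it. The forward steps must tolerate a free tertiary alcohol and the bromide.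

**C7 bromide (18 ⇒ 17 ⇒ 16 ⇒ 15 ⇒ 13).** After adjusting C1' (aldehyde 18 from diol 17, from silyl ether 16), the C7–H bond is cut to bromoalkene 15, and 15 is traced to ketone 13. Displacement at C7 is not an option next to C7a, and an alkyl radical that picks up bromine would tend to take it axially. The reverse order, an α-bromo radical that picks up hydrogen, places the small atom on the axial path anti to the angular methyl and leaves bromine equatorial. The forward reaction must hydrogenate a bromoalkene without cleaving C–Br and needs a substrate free of other alkenes.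

**C4 methyl (13 ⇒ 12).** Cutting C4–CH3 gives the trans-hydrindane-4,7-dione 12. Its two carbonyls differ: C4 is flanked by a CH, C7 by the quaternary C7a. The axial C7a methyl allows only equatorial attack at C4, which gives the axial alcohol of the target. The forward step needs site selection and a non-basic methyl donor, because C3a is enolisable in 12.

**C5–C6 (12 ⇒ 11 ⇒ 10).** The C5–C6 bond joins two former methyl groups, so 12 is cut to bis(enol silane) 11 and the trans-diacetylcyclopentane 10. The neighbouring cut, an aldol between the two acetyls, would close a five-membered ring and lose the 1,4-dioxygen pattern. Bringing C5 and C6 in from outside would waste the alkyne carbons. The precursor is monocyclic, and the forward step is an intramolecular oxidative enol silane coupling.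

**C3a and the cyclobutene (10 ⇒ 9 ⇒ 7).** Diketone 10 is the C3a epimer of the all-cis diketone 9, which is reconnected at C4=C7 to the cyclobutene 7. The cis fusion of the bicyclo[3.2.0] skeleton is paid for by one epimerisation, placed at the monocyclic stage where the preference for the trans,trans isomer is large. In the bicyclic dione 12 the preference would be small.

**C3–C1' (7 ⇒ 6 ⇒ 4 ⇒ 3).** The silyl ether 7 comes from alcohol 6; the C3–H bond is cut to the exocyclic alkene 4 (hydroboration from the convex face of the folded bicycle), and C3=C1' is cut to ketone 3. The carbonyl that activates the enone in the key step thus becomes the attachment point of the chain.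

**Key cut (3 ⇒ 1 + 2).** Cutting C3a–C4 and C7a–C7 of the cyclobutene gives 3-methylcyclopent-2-enone 1 and but-2-yne 2, both commercial. One step creates the quaternary C7a and attaches C4 to C7 with their two future ring carbons. The alkyne is symmetrical, so only the absolute configuration has to be controlled.

## Roads not taken

**Alternative 1:** An acyclic 1,7-enyne A1, carrying the C4 carbinol from the chiral pool, would be closed with Co2(CO)8 and N-methylmorpholine N-oxide to the bicyclic cyclopentenone A2, forming C3a–C7a, C1–C2 and C2–C3 and both rings at once.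
- Merits: this is better than the chosen plan in ring-forming economy (one step against photocycloaddition, ozonolysis and coupling), and it needs no unproven asymmetric step.
- Weak points: C7a would be set only by 1,3-induction from C4 across a forming ring. A 1,7-enyne with a 1,1-disubstituted alkene is a slow substrate class. A2 carries a C2 carbonyl that must be removed and a tetrasubstituted C3=C3a alkene whose reduction must add the two hydrogens anti and trans to the C7a methyl, which neither hydrogenation nor dissolving-metal reduction secures for a hydrindane. The C7 bromide problem remains unsolved.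
- Comparison: the chosen plan sets C3, C3a, C4 and C7 each under a single, identifiable control element and has no surplus functionality to remove.

**Alternative 2:** An acyclic chlorodiene A3 would be cyclised with a bromonium donor (Et2SBr·SbCl5Br, or 1,3-dibromo-5,5-dimethylhydantoin with a chiral thiophosphoramide), forming C7–Br and C7a–C3a to give the bromocyclohexanone A4.
- Merits: it solves the hardest functional group of the target, the neopentylic bromide cis to the angular methyl, in the ring-forming step itself. The chosen plan needs two steps and takes a stereochemical risk there.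
- Weak points: enantiocontrol in bromonium cyclisations is modest and substrate-dependent. A chloroalkene is a weak terminator. From A4 the five-membered ring, C3a (trans), C3 and C4 all have to be built by enolate and organometallic chemistry on a ring that already holds the base-sensitive bromide, with an open choice of enolisation between C3a and C5.
- Comparison: the chosen plan installs bromine only after the skeleton and the tertiary alcohol are in place, though it still carries it through six mild steps.

**Alternative 3:** A quinone-derived trans-fused bromo-decalinol A5 would be ozonised (O3, then Me2S) to dialdehyde A6 and closed with piperidinium acetate to the cyclopentene carbaldehyde A7, forming C2=C3.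
- Merits: every reaction has close precedent, the Diels–Alder entry has reliable catalytic asymmetric versions, and A7 offers a handle at C3 whose configuration can be corrected by epimerisation. In precedent this road is better than the chosen plan.
- Weak points: A5 already requires the C4 carbinol, the C7 bromide and the trans fusion to be solved on a decalin, so the difficult chemistry is only moved. A6 has two enolisable aldehydes and can give the regioisomeric enal. Its C4 hydroxyl lies gauche to the C3 arm and can close a lactol on the aldehyde that has to act as the donor. The C2=C3 alkene must later be saturated without touching C–Br. A ring is built larger and then cut.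
- Comparison: the chosen plan has the five-membered ring from the first step and sacrifices only the cyclobutene, all four carbons of which end up in the product.

Key step: step 1

Remarks on the chemistry:
- **Assumption:** the Lewis acid built from (S)-α,α-bis(3,5-dimethylphenyl)prolinol is taken to shield the enone face that leads to (1S,5S)-3. If it favours the mirror image, the Lewis acid from the (R)-prolinol is used and nothing else changes.
- **Lewis acid:** the oxazaborolidine is prepared beforehand in two operations (aryl Grignard addition to a proline ester, condensation with 2,4,6-trifluorophenylboronic acid) and activated with AlBr3 in the reactor. It is a reagent and is not counted.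

## Route

Step 1
Reactants: 1 3-methylcyclopent-2-en-1-one; 2 but-2-yne
Product: 3 (1S,5S)-5,6,7-trimethylbicyclo[3.2.0]hept-6-en-2-one
Conditions: hν (366 nm), oxazaborolidine·AlBr3 (50 mol %), 2 (10 equiv), CH2Cl2, −75 °C, stopped at partial conversion, 1 recovered
Reagents that add atoms: none
Why: Proposed new method: coordination of the AlBr3-activated oxazaborolidine to the carbonyl oxygen of 1 shifts the enone π–π* band to longer wavelength, so that at 366 nm mainly the chiral complex absorbs; after intersystem crossing the triplet enone forms a first C–C bond to 2, giving a triplet 1,4-biradical that recombines after spin inversion. The closest known reactions are the racemic enone–alkyne (2+2) photocycloaddition and the enone–alkene (2+2) photocycloaddition mediated by this class of chiral Lewis acid. The cyclobutene ring therefore closes stepwise, by radical recombination of the biradical and not in a concerted way, forming C3a–C4 and C7a–C7. The quaternary C7a is set by the catalyst, whose aryl groups cover one face of the bound enone; C3a follows from the ring fusion, since a four-membered ring on a cyclopentane can only be cis. No regiochemistry arises because 2 is symmetrical, so the step needs only face selection and product survival. Product 3 is a β,γ-unsaturated ketone that is nearly transparent at 366 nm, and stopping at partial conversion limits its photochemical 1,3-acyl shift.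

Step 2
Reactants: 3 (1S,5S)-5,6,7-trimethylbicyclo[3.2.0]hept-6-en-2-one
Product: 4 (1S,5S)-5,6,7-trimethyl-2-methylidenebicyclo[3.2.0]hept-6-ene
Conditions: Ph3PCH3Br, KOt-Bu, THF, 0 to 23 °C; volatile product carried on as a solution
Reagents that add atoms: methyltriphenylphosphonium bromide, C[P+](c1ccccc1)(c1ccccc1)c1ccccc1.[Br-]
Why: Wittig methylenation of a cyclopentanone. C3a cannot epimerise because only the cis fusion exists, and migration of the cyclobutene double bond into conjugation would place an alkene at the bridgehead.

Step 3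
Reactants: 4 (1S,5S)-5,6,7-trimethyl-2-methylidenebicyclo[3.2.0]hept-6-ene
Product: 6 [(1S,2R,5S)-5,6,7-trimethylbicyclo[3.2.0]hept-6-en-2-yl]methanol, via B-alkyl-9-borabicyclo[3.3.1]nonane 5 (not isolated)
Conditions: 9-BBN, THF, 0 to 23 °C; then NaOH, H2O2, 0 to 23 °C
Reagents that add atoms: 9-borabicyclo[3.3.1]nonane, B1C2CCCC1CCC2 (boron and its ring stay in 5 only); hydrogen peroxide, OO
Why: Anti-Markovnikov hydroboration–oxidation. The bulky borane reacts only with the 1,1-disubstituted alkene and not with the tetrasubstituted cyclobutene. It delivers hydrogen to C3 from the convex face, away from the cyclobutene and its C4 methyl, so C1' ends on the cyclobutene face, which is the C3 configuration of 24.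

Step 4
Reactants: 6 [(1S,2R,5S)-5,6,7-trimethylbicyclo[3.2.0]hept-6-en-2-yl]methanol
Product: 7 tert-butyl{[(1S,2R,5S)-5,6,7-trimethylbicyclo[3.2.0]hept-6-en-2-yl]methoxy}diphenylsilane
Conditions: t-BuPh2SiCl, imidazole, DMF, 23 °C
Reagents that add atoms: tert-butyl(chloro)diphenylsilane, CC(C)(C)[Si](Cl)(c1ccccc1)c1ccccc1
Why: Silylation of a primary alcohol. This ether withstands ozone, carbonate, amide base, the cerium oxidant and the organocerium reagent, and is later removed with buffered fluoride.

Step 5
Reactants: 7 tert-butyl{[(1S,2R,5S)-5,6,7-trimethylbicyclo[3.2.0]hept-6-en-2-yl]methoxy}diphenylsilane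
Product: 9 1,1'-[(1S,2R,3R)-3-({[tert-butyl(diphenyl)silyl]oxy}methyl)-1-methylcyclopentane-1,2-diyl]di(ethan-1-one), via secondary ozonide 8 (not isolated)
Conditions: O3, CH2Cl2, −78 °C; then PPh3, −78 to 23 °C
Reagents that add atoms: ozone, [O-][O+]=O
Why: Ozonolysis of a tetrasubstituted cyclobutene: cycloaddition, cycloreversion and recombination give ozonide 8, which PPh3 reduces to the two methyl ketones. The strain of the four-membered ring is released and C4 and C7 become carbonyl carbons.

Step 6
Reactants: 9 all-cis diketone (1S,2R,3R)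
Product: 10 1,1'-[(1S,2S,3R)-3-({[tert-butyl(diphenyl)silyl]oxy}methyl)-1-methylcyclopentane-1,2-diyl]di(ethan-1-one)
Conditions: K2CO3, MeOH, 0 to 23 °C, followed by NMR
Reagents that add atoms: none
Why: Base-mediated epimerisation through the C3a enolate. In 9 the C4 acetyl is cis to both the C3 silyloxymethyl group and the C7 acetyl, in 10 it is trans to both, so the equilibrium should lie well on the side of 10 (C3a set). Carbonate in methanol is chosen because aldol condensation of a 1,4-diketone to a cyclopentenone needs stronger base, and in 10 the two acetyls can no longer reach each other without forming a trans-fused bicyclo[3.3.0] ring.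

Step 7
Reactants: 10 trans-diketone (1S,2S,3R)
Product: 11 tert-butyl{[(1R,2S,3S)-3-methyl-2,3-bis{1-[(trimethylsilyl)oxy]ethenyl}cyclopentyl]methoxy}diphenylsilane
Conditions: LiN(i-Pr)2, Me3SiCl (premixed), THF, −78 °C, 10 added last; Et3N, pentane, cold aq. NaHCO3; used crude
Reagents that add atoms: chlorotrimethylsilane, C[Si](C)(C)Cl
Why: Kinetic enolisation with in situ silylation. The amide removes a methyl proton of each acetyl (C7a is quaternary, the C3a hydrogen is tertiary and hindered), and the silyl chloride traps each enolate before it can add to the other carbonyl. C3a is not touched.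

Step 8
Reactants: 11 bis(trimethylsilyl enol ether)
Product: 12 (3R,3aS,7aS)-3-({[tert-butyl(diphenyl)silyl]oxy}methyl)-7a-methylhexahydro-1H-indene-4,7-dione
Conditions: Ce(NH4)2(NO3)6 (2.2 equiv), NaHCO3, MeCN, −30 °C, high dilution
Reagents that add atoms: none
Why: Intramolecular oxidative coupling of a bis(silyl enol ether). One-electron oxidation of one enol silane gives an electrophilic α-carbonyl radical at C5, which adds to the terminal carbon C6 of the second enol silane in the 6-endo mode preferred on 1,1-disubstituted alkenes; a second oxidation and loss of both silyl groups give the 1,4-dione. The trans-disposed arms close a trans-hydrindane, and the bicarbonate buffer keeps C3a from equilibrating.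

Step 9
Reactants: 12 trans-hydrindane-4,7-dione
Product: 13 (3R,3aS,4R,7aS)-3-({[tert-butyl(diphenyl)silyl]oxy}methyl)-4-hydroxy-4,7a-dimethyloctahydro-7H-inden-7-one
Conditions: MeLi (1.2 equiv), CeCl3 (1.3 equiv), THF, −78 °C
Reagents that add atoms: methyllithium, [Li]C
Why: 1,2-Addition of a non-basic organocerium reagent, which avoids enolisation at C3a. C4 is flanked by a CH and C7 by the quaternary C7a, so the first equivalent should add at C4. The axial C7a methyl blocks the β face, so methyl enters equatorially from the α face and the hydroxyl ends axial and β (C4 set).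

Step 10
Reactants: 13 hydroxy ketone
Product: 15 (3R,3aS,4R,7aS)-7-bromo-3-({[tert-butyl(diphenyl)silyl]oxy}methyl)-4,7a-dimethyl-2,3,3a,4,5,7a-hexahydro-1H-inden-4-ol, via C7 hydrazone 14 (not isolated)
Conditions: N2H4·H2O, Et3N, EtOH, 80 °C; concentrate; then N-bromosuccinimide (2.2 equiv), pyridine, CH2Cl2, −10 to 23 °C
Reagents that add atoms: hydrazine, NN (nitrogen stays in 14 only); N-bromosuccinimide, BrN1C(=O)CCC1=O
Why: Hydrazone formation followed by Barton-type oxidative halogenation: N-bromination, loss of HBr to the diazo compound, C-bromination, then loss of N2 and of a C6 proton. C7a is quaternary, so the alkene can form only towards C6, and the free tertiary alcohol is not affected.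

Step 11
Reactants: 15 bromoalkene
Product: 16 (3R,3aS,4R,7S,7aS)-7-bromo-3-({[tert-butyl(diphenyl)silyl]oxy}methyl)-4,7a-dimethyloctahydro-1H-inden-4-ol
Conditions: Mn(dpm)3 (10 mol %; dpm = 2,2,6,6-tetramethylheptane-3,5-dionate), PhSiH3, t-BuOOH, i-PrOH, 23 °C
Reagents that add atoms: none
Why: Metal-hydride hydrogen-atom-transfer hydrogenation, a reaction type that converts haloalkenes into alkyl halides without cleaving the carbon–halogen bond. Hydrogen adds first to C6 and gives the bromine-stabilised C7 radical. This radical takes its second hydrogen along the axial path on the α face, anti to the axial C7a methyl, so bromine ends equatorial and β (C7 set).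

Step 12
Reactants: 16 silyl ether bromide
Product: 17 (3R,3aS,4R,7S,7aS)-7-bromo-3-(hydroxymethyl)-4,7a-dimethyloctahydro-1H-inden-4-ol
Conditions: Bu4NF, AcOH, THF, 0 to 23 °C
Reagents that add atoms: none
Why: Fluoride cleavage of the silyl ether under buffered conditions. The equatorial bromide has no anti-periplanar hydrogen, and no free base is present to force an elimination.

Step 13
Reactants: 17 bromo diol
Product: 18 (3R,3aS,4R,7S,7aS)-7-bromo-4-hydroxy-4,7a-dimethyloctahydro-1H-indene-3-carbaldehyde
Conditions: Dess–Martin periodinane, CH2Cl2, 0 to 23 °C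
Reagents that add atoms: none
Why: Dess–Martin oxidation of the primary alcohol; the tertiary alcohol cannot be oxidised. The formyl group at C3 is already trans to C4, the more stable arrangement, so enolisation would do no harm, and the trans relationship prevents lactol formation with the C4 hydroxyl.

Step 14
Reactants: 18 hydroxy aldehyde
Product: 19 (3R,3aS,4R,7S,7aS)-7-bromo-3-(1-hydroxy-2-methylprop-2-en-1-yl)-4,7a-dimethyloctahydro-1H-inden-4-ol (both C1' epimers)
Conditions: CH2=C(CH3)MgBr (2.5 equiv), THF, −78 °C
Reagents that add atoms: isopropenylmagnesium bromide, CC(=C)[Mg]Br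
Why: Grignard addition to the aldehyde forms C1'–C2'; the first equivalent is consumed by the C4 hydroxyl. The configuration at C1' is irrelevant because both epimers converge in step 15.

Step 15
Reactants: 19 allylic alcohol; 20 triethyl orthoacetate
Product: 22 ethyl (4E)-5-[(3S,3aS,4R,7S,7aS)-7-bromo-4-hydroxy-4,7a-dimethyloctahydro-1H-inden-3-yl]-4-methylpent-4-enoate, via mixed ketene acetal 21 (not isolated)
Conditions: 20 (8 equiv), EtCO2H (0.1 equiv), xylene, 135 °C, EtOH distilled off; mild aqueous acid work-up
Reagents that add atoms: none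
Why: Johnson–Claisen rearrangement. Orthoester exchange and loss of ethanol give ketene acetal 21, whose chair transition state with the ring residue pseudo-equatorial forms C3'–C4' and the (E)-C1'=C2' alkene. This is the standard case for E-trisubstituted alkenes from 2-methylallyl carbinols, and the hindered axial C4 hydroxyl should exchange only slowly and reversibly.

Step 16
Reactants: 22 ester
Product: 23 (4E)-5-[(3S,3aS,4R,7S,7aS)-7-bromo-4-hydroxy-4,7a-dimethyloctahydro-1H-inden-3-yl]-4-methylpent-4-enal
Conditions: i-Bu2AlH (2.2 equiv), CH2Cl2, −78 °C; aq. potassium sodium tartrate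
Reagents that add atoms: none
Why: Partial reduction of the ester at −78 °C, where the aluminium hemiacetal persists until work-up. The alkyl bromide and the alkene are inert; one equivalent is consumed by the hydroxyl.

Step 17
Reactants: 23 aldehyde
Product: 24 (3S,3aS,4R,7S,7aS)-7-bromo-3-[(1E)-2,6-dimethylhepta-1,5-dien-1-yl]-4,7a-dimethyloctahydro-1H-inden-4-ol
Conditions: i-PrPPh3I, n-BuLi, THF, 0 °C; then 23, −78 to 23 °C
Reagents that add atoms: isopropyltriphenylphosphonium iodide, CC(C)[P+](c1ccccc1)(c1ccccc1)c1ccccc1.[I-]
Why: Wittig olefination with the non-stabilised isopropylidene ylide forms C5'=C6', where no geometry arises. The equatorial bromide offers no anti-periplanar hydrogen for elimination, and the C4 alkoxide is a spectator.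

## Compound list

1 | 3-methylcyclopent-2-en-1-one | CC1=CC(=O)CC1 | starting material
2 | but-2-yne | CC#CC | starting material
3 | (1S,5S)-5,6,7-trimethylbicyclo[3.2.0]hept-6-en-2-one (cis-fused) | CC1=C(C)[C@@]2(C)CCC(=O)[C@@H]12 | intermediate
4 | (1S,5S)-5,6,7-trimethyl-2-methylidenebicyclo[3.2.0]hept-6-ene | CC1=C(C)[C@@]2(C)CCC(=C)[C@@H]12 | intermediate
5 | 9-{[(1S,2R,5S)-5,6,7-trimethylbicyclo[3.2.0]hept-6-en-2-yl]methyl}-9-borabicyclo[3.3.1]nonane | C(B1C2CCCC1CCC2)[C@@H]1CC[C@]2(C)C(C)=C(C)[C@H]12 | intermediate (not isolated)
6 | [(1S,2R,5S)-5,6,7-trimethylbicyclo[3.2.0]hept-6-en-2-yl]methanol (CH2OH on the cyclobutene face) | OC[C@@H]1CC[C@]2(C)C(C)=C(C)[C@H]12 | intermediate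
7 | tert-butyl{[(1S,2R,5S)-5,6,7-trimethylbicyclo[3.2.0]hept-6-en-2-yl]methoxy}diphenylsilane | CC(C)(C)[Si](OC[C@@H]1CC[C@]2(C)C(C)=C(C)[C@H]12)(c1ccccc1)c1ccccc1 | intermediate
8 | secondary ozonide of 7 (1,2,4-trioxolane spanning C4 and C7; orientation of the peroxide bridge not defined, either form gives 9) | CC(C)(C)[Si](OC[C@@H]1CC[C@]2(C)C3(C)OOC(C)(O3)[C@H]12)(c1ccccc1)c1ccccc1 | intermediate (not isolated)
9 | 1,1'-[(1S,2R,3R)-3-({[tert-butyl(diphenyl)silyl]oxy}methyl)-1-methylcyclopentane-1,2-diyl]di(ethan-1-one) (all-cis) | CC(C)(C)[Si](OC[C@@H]1CC[C@](C)(C(C)=O)[C@@H]1C(C)=O)(c1ccccc1)c1ccccc1 | intermediate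
10 | 1,1'-[(1S,2S,3R)-3-({[tert-butyl(diphenyl)silyl]oxy}methyl)-1-methylcyclopentane-1,2-diyl]di(ethan-1-one) (C4 acetyl trans to both neighbours) | CC(C)(C)[Si](OC[C@@H]1CC[C@](C)(C(C)=O)[C@H]1C(C)=O)(c1ccccc1)c1ccccc1 | intermediate
11 | tert-butyl{[(1R,2S,3S)-3-methyl-2,3-bis{1-[(trimethylsilyl)oxy]ethenyl}cyclopentyl]methoxy}diphenylsilane | CC(C)(C)[Si](OC[C@@H]1CC[C@](C)(C(=C)O[Si](C)(C)C)[C@H]1C(=C)O[Si](C)(C)C)(c1ccccc1)c1ccccc1 | intermediate
12 | (3R,3aS,7aS)-3-({[tert-butyl(diphenyl)silyl]oxy}methyl)-7a-methylhexahydro-1H-indene-4,7-dione (trans-fused) | CC(C)(C)[Si](OC[C@@H]1CC[C@]2(C)C(=O)CCC(=O)[C@@H]12)(c1ccccc1)c1ccccc1 | intermediate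
13 | (3R,3aS,4R,7aS)-3-({[tert-butyl(diphenyl)silyl]oxy}methyl)-4-hydroxy-4,7a-dimethyloctahydro-7H-inden-7-one | CC(C)(C)[Si](OC[C@@H]1CC[C@]2(C)C(=O)CC[C@@](C)(O)[C@@H]12)(c1ccccc1)c1ccccc1 | intermediate
14 | (3R,3aS,4R,7aS)-3-({[tert-butyl(diphenyl)silyl]oxy}methyl)-7-hydrazinylidene-4,7a-dimethyloctahydro-1H-inden-4-ol | CC(C)(C)[Si](OC[C@@H]1CC[C@]2(C)C(=NN)CC[C@@](C)(O)[C@@H]12)(c1ccccc1)c1ccccc1 | intermediate (not isolated)
15 | (3R,3aS,4R,7aS)-7-bromo-3-({[tert-butyl(diphenyl)silyl]oxy}methyl)-4,7a-dimethyl-2,3,3a,4,5,7a-hexahydro-1H-inden-4-ol | CC(C)(C)[Si](OC[C@@H]1CC[C@]2(C)C(Br)=CC[C@@](C)(O)[C@@H]12)(c1ccccc1)c1ccccc1 | intermediate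
16 | (3R,3aS,4R,7S,7aS)-7-bromo-3-({[tert-butyl(diphenyl)silyl]oxy}methyl)-4,7a-dimethyloctahydro-1H-inden-4-ol | CC(C)(C)[Si](OC[C@@H]1CC[C@]2(C)[C@@H](Br)CC[C@@](C)(O)[C@@H]12)(c1ccccc1)c1ccccc1 | intermediate
17 | (3R,3aS,4R,7S,7aS)-7-bromo-3-(hydroxymethyl)-4,7a-dimethyloctahydro-1H-inden-4-ol | OC[C@@H]1CC[C@]2(C)[C@@H](Br)CC[C@@](C)(O)[C@@H]12 | intermediate
18 | (3R,3aS,4R,7S,7aS)-7-bromo-4-hydroxy-4,7a-dimethyloctahydro-1H-indene-3-carbaldehyde | O=C[C@@H]1CC[C@]2(C)[C@@H](Br)CC[C@@](C)(O)[C@@H]12 | intermediate
19 | (3R,3aS,4R,7S,7aS)-7-bromo-3-(1-hydroxy-2-methylprop-2-en-1-yl)-4,7a-dimethyloctahydro-1H-inden-4-ol (both C1' epimers) | CC(=C)C(O)[C@@H]1CC[C@]2(C)[C@@H](Br)CC[C@@](C)(O)[C@@H]12 | intermediate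
20 | triethyl orthoacetate | CCOC(C)(OCC)OCC | starting material
21 | mixed ketene acetal of 19 (1-ethoxyethenyl ether at C1') | C=C(OCC)OC(C(C)=C)[C@@H]1CC[C@]2(C)[C@@H](Br)CC[C@@](C)(O)[C@@H]12 | intermediate (not isolated)
22 | ethyl (4E)-5-[(3S,3aS,4R,7S,7aS)-7-bromo-4-hydroxy-4,7a-dimethyloctahydro-1H-inden-3-yl]-4-methylpent-4-enoate | CCOC(=O)CC/C(C)=C/[C@@H]1CC[C@]2(C)[C@@H](Br)CC[C@@](C)(O)[C@@H]12 | intermediate
23 | (4E)-5-[(3S,3aS,4R,7S,7aS)-7-bromo-4-hydroxy-4,7a-dimethyloctahydro-1H-inden-3-yl]-4-methylpent-4-enal | O=CCC/C(C)=C/[C@@H]1CC[C@]2(C)[C@@H](Br)CC[C@@](C)(O)[C@@H]12 | intermediate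
24 | (3S,3aS,4R,7S,7aS)-7-bromo-3-[(1E)-2,6-dimethylhepta-1,5-dien-1-yl]-4,7a-dimethyloctahydro-1H-inden-4-ol | CC(C)=CCC/C(C)=C/[C@@H]1CC[C@]2(C)[C@@H](Br)CC[C@@](C)(O)[C@@H]12 | target

## Step count and least certain steps

Total: 17 steps. Longest linear sequence: 17 steps, from 1 and 2 to 24 (20 is commercial and enters at step 15).

**Step 1 (key step, proposed new method).** Face discrimination may be poor with an alkyne partner, and unsensitised background reaction of uncomplexed enone may erode it, because alkynes add to triplet enones more slowly than alkenes. The fallback sets out from 1 and 2 and returns at 3.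
- Unsensitised irradiation of 1 with excess 2 (medium-pressure mercury lamp, Pyrex filter, CH2Cl2, −40 °C), the known racemic reaction, gives racemic 5,6,7-trimethylbicyclo[3.2.0]hept-6-en-2-one F1.
- NaBH4 attacks from the convex face to give racemic endo (1RS,2SR,5RS)-5,6,7-trimethylbicyclo[3.2.0]hept-6-en-2-ol F2.
- Lipase-catalysed acylation (Candida antarctica lipase B, vinyl acetate) is expected, from the usual preference for the R carbinol, to give (1S,2R,5S)-5,6,7-trimethylbicyclo[3.2.0]hept-6-en-2-yl acetate F3, separable from the unreacted antipodal alcohol.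
- Methanolysis (K2CO3, MeOH) gives (1S,2R,5S)-5,6,7-trimethylbicyclo[3.2.0]hept-6-en-2-ol F4, and Dess–Martin oxidation returns enantiopure 3.
- If the enzyme prefers the other enantiomer, the unreacted alcohol is oxidised instead.

**Step 6.** Intramolecular aldol condensation of the cis-1,4-diketone may compete with enolisation at the hindered C3a, funnelling material into a bicyclo[3.3.0]octenone. The fallback sets out from 9 and returns at 12.
- In situ silylation (LiN(i-Pr)2, Me3SiCl, −78 °C), which cannot lead to aldol products, gives the cis bis(enol silane) tert-butyl{[(1R,2R,3S)-3-methyl-2,3-bis{1-[(trimethylsilyl)oxy]ethenyl}cyclopentyl]methoxy}diphenylsilane F5.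
- Oxidative coupling with Ce(NH4)2(NO3)6 gives the cis-fused dione (3R,3aR,7aS)-3-({[tert-butyl(diphenyl)silyl]oxy}methyl)-7a-methylhexahydro-1H-indene-4,7-dione F6.
- F6 is equilibrated at C3a (DBU, toluene) to 12, in a ring system where no aldol closure is possible.
- The preference for 12 at this stage rests only on the C3 substituent, so the cis isomer would have to be recycled.

**Step 8.** The radical cation may be intercepted by nitrate or lose its silyl group before ring closure, or couple intermolecularly. The fallback sets out from 11 and returns at 12.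
- One equivalent of N-bromosuccinimide (THF, −78 °C) brominates one enol silane. It gives the pair of bromomethyl ketones 2-bromo-1-[(1S,2S,3R)-3-({[tert-butyl(diphenyl)silyl]oxy}methyl)-1-methyl-2-{1-[(trimethylsilyl)oxy]ethenyl}cyclopentyl]ethan-1-one F7 and 2-bromo-1-[(1S,2S,5R)-5-({[tert-butyl(diphenyl)silyl]oxy}methyl)-2-methyl-2-{1-[(trimethylsilyl)oxy]ethenyl}cyclopentyl]ethan-1-one F8.
- A mild fluoride source (Bu4N[Ph3SiF2]) releases the remaining enolate, which closes C5–C6 by 6-exo alkylation.
- Both regioisomers give the same dione 12.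

**Step 9.** Site selection between the C4 and C7 carbonyls may be poor, or double addition may occur, because each carbonyl is hindered in a different way. The fallback sets out from 12 and returns at 13.
- Buffered desilylation (Bu4NF, AcOH) gives (3R,3aS,7aS)-3-(hydroxymethyl)-7a-methylhexahydro-1H-indene-4,7-dione F9.
- Me3Al (3 equiv, CH2Cl2, −78 to 0 °C) forms an aluminium alkoxide at C1' that activates the nearby C4 carbonyl from the α side and directs methylation there, giving (3R,3aS,4R,7aS)-4-hydroxy-3-(hydroxymethyl)-4,7a-dimethyloctahydro-7H-inden-7-one F10.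
- Selective silylation of the primary alcohol (t-BuPh2SiCl, imidazole) gives 13.

**Step 11.** Hydrogen may be delivered to the wrong face of the C7 radical, giving the axial bromide, or the alkene may be sluggish and bromine lost by reduction. The fallback sets out from 13 and returns at 16.
- Hydrazone 14 is oxidised with CuBr2 and LiOt-Bu to the geminal dibromide (3R,3aS,4R,7aS)-7,7-dibromo-3-({[tert-butyl(diphenyl)silyl]oxy}methyl)-4,7a-dimethyloctahydro-1H-inden-4-ol F11.
- Mono-reduction with Bu3SnH (1.05 equiv, Et3B, air, toluene, −78 °C) generates the same α-bromo radical without an alkene. The bulky tin hydride should approach from the α face, anti to the angular methyl, to give 16.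

## Further compounds

F1 | step 1 | racemic 5,6,7-trimethylbicyclo[3.2.0]hept-6-en-2-one (cis-fused; one enantiomer drawn) | CC1=C(C)[C@@]2(C)CCC(=O)[C@@H]12
F2 | step 1 | racemic (1RS,2SR,5RS)-5,6,7-trimethylbicyclo[3.2.0]hept-6-en-2-ol (endo alcohol; one enantiomer drawn) | CC1=C(C)[C@@]2(C)CC[C@@H](O)[C@@H]12
F3 | step 1 | (1S,2R,5S)-5,6,7-trimethylbicyclo[3.2.0]hept-6-en-2-yl acetate | CC1=C(C)[C@@]2(C)CC[C@@H](OC(C)=O)[C@@H]12
F4 | step 1 | (1S,2R,5S)-5,6,7-trimethylbicyclo[3.2.0]hept-6-en-2-ol | CC1=C(C)[C@@]2(C)CC[C@@H](O)[C@@H]12
F5 | step 6 | tert-butyl{[(1R,2R,3S)-3-methyl-2,3-bis{1-[(trimethylsilyl)oxy]ethenyl}cyclopentyl]methoxy}diphenylsilane (all-cis) | CC(C)(C)[Si](OC[C@@H]1CC[C@](C)(C(=C)O[Si](C)(C)C)[C@@H]1C(=C)O[Si](C)(C)C)(c1ccccc1)c1ccccc1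
F6 | step 6 | (3R,3aR,7aS)-3-({[tert-butyl(diphenyl)silyl]oxy}methyl)-7a-methylhexahydro-1H-indene-4,7-dione (cis-fused) | CC(C)(C)[Si](OC[C@@H]1CC[C@]2(C)C(=O)CCC(=O)[C@H]12)(c1ccccc1)c1ccccc1
F7 | step 8 | 2-bromo-1-[(1S,2S,3R)-3-({[tert-butyl(diphenyl)silyl]oxy}methyl)-1-methyl-2-{1-[(trimethylsilyl)oxy]ethenyl}cyclopentyl]ethan-1-one (bromine on C6) | CC(C)(C)[Si](OC[C@@H]1CC[C@](C)(C(=O)CBr)[C@H]1C(=C)O[Si](C)(C)C)(c1ccccc1)c1ccccc1
F8 | step 8 | 2-bromo-1-[(1S,2S,5R)-5-({[tert-butyl(diphenyl)silyl]oxy}methyl)-2-methyl-2-{1-[(trimethylsilyl)oxy]ethenyl}cyclopentyl]ethan-1-one (bromine on C5) | CC(C)(C)[Si](OC[C@@H]1CC[C@](C)(C(=C)O[Si](C)(C)C)[C@H]1C(=O)CBr)(c1ccccc1)c1ccccc1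
F9 | step 9 | (3R,3aS,7aS)-3-(hydroxymethyl)-7a-methylhexahydro-1H-indene-4,7-dione | OC[C@@H]1CC[C@]2(C)C(=O)CCC(=O)[C@@H]12
F10 | step 9 | (3R,3aS,4R,7aS)-4-hydroxy-3-(hydroxymethyl)-4,7a-dimethyloctahydro-7H-inden-7-one | OC[C@@H]1CC[C@]2(C)C(=O)CC[C@@](C)(O)[C@@H]12
F11 | step 11 | (3R,3aS,4R,7aS)-7,7-dibromo-3-({[tert-butyl(diphenyl)silyl]oxy}methyl)-4,7a-dimethyloctahydro-1H-inden-4-ol | CC(C)(C)[Si](OC[C@@H]1CC[C@]2(C)C(Br)(Br)CC[C@@](C)(O)[C@@H]12)(c1ccccc1)c1ccccc1
A1 | alternative 1 | 2-{(3R)-6-[(tert-butyldiphenylsilyl)oxy]-3-methyl-3-[(triethylsilyl)oxy]hex-4-yn-1-yl}-2-(prop-1-en-2-yl)-1,3-dioxolane | C=C(C)C1(OCCO1)CC[C@@](C)(O[Si](CC)(CC)CC)C#CCO[Si](c1ccccc1)(c1ccccc1)C(C)(C)C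
A2 | alternative 1 | (4R,7aS)-3-({[tert-butyl(diphenyl)silyl]oxy}methyl)-4,7a-dimethyl-4-[(triethylsilyl)oxy]-4,5,6,7a-tetrahydro-1H-inden-2-one 7-ethylene ketal | O=C1C[C@]2(C)C3(OCCO3)CC[C@@](C)(O[Si](CC)(CC)CC)C2=C1CO[Si](c1ccccc1)(c1ccccc1)C(C)(C)C
A3 | alternative 2 | (4E)-8-chloro-1,1-dimethoxy-4-methylnona-4,8-diene | COC(OC)CC/C(C)=C/CCC(Cl)=C
A4 | alternative 2 | (3S,4S)-4-bromo-3-(3,3-dimethoxypropyl)-3-methylcyclohexan-1-one | COC(OC)CC[C@]1(C)[C@@H](Br)CCC(=O)C1
A5 | alternative 3 | trans-fused 4-bromo-1,4a-dimethyl-1,2,3,4,4a,5,8,8a-octahydronaphthalen-1-ol (configuration as in the target) | C1=CC[C@]2(C)[C@@H](Br)CC[C@@](C)(O)[C@H]2C1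
A6 | alternative 3 | 2,2'-(3-bromo-6-hydroxy-2,6-dimethylcyclohexane-1,2-diyl)diacetaldehyde (arms trans, configuration as in the target) | O=CC[C@]1(C)[C@@H](Br)CC[C@@](C)(O)[C@H]1CC=O
A7 | alternative 3 | 7-bromo-4-hydroxy-4,7a-dimethyl-3a,4,5,6,7,7a-hexahydro-1H-indene-3-carbaldehyde (C2=C3) | O=CC1=CC[C@]2(C)[C@@H](Br)CC[C@@](C)(O)[C@@H]12
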